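The route rests on cutting the C3–C3a bond of the cyclopentane (ring A, azulene numbering). The cis pair of C3a hydroxyl and C3 isopropyl, next to the C8a methyl of the cis-fused hydroazulene, is the retron of an intramolecular carbonyl-ene reaction. In one operation the saturated ketone of a monocyclic cycloheptenedione (ring B) is attacked by its own 4-methylpent-3-enyl side chain. Ring A closes, the tertiary alcohol and the three-carbon branch appear, and C3 and C3a are set from the lone quaternary centre C8a. The precursor is geraniol plus a five-carbon piece. C8a comes from an epoxide through a stereospecific 1,2-acyl shift.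

Key step: step 11

Remark on the chemistry: azulene numbering is used for the bicyclic compounds. C3 bears the isopropyl group, C3a the hydroxyl, C6 the vinylic methyl, C8 the ester oxygen and C8a the angular methyl. The same labels are used for the corresponding atoms of monocyclic 14.

Step 1
Reactants: 1 geraniol
Product: 2 (2S,3S)-2,3-epoxygeraniol
Conditions: Ti(OiPr)4 (5 mol %), L-(+)-diethyl tartrate (6 mol %), t-BuOOH, 4 Å MS, CH2Cl2, −20 °C
Reagents that add atoms: tert-butyl hydroperoxide CC(C)(C)OO
Why: Sharpless asymmetric epoxidation, in which the allylic alcohol binds to the titanium tartrate complex, the L-(+)-tartrate directs oxygen to the face that gives the (2S,3S)-epoxide, and the remote 6,7-alkene, lacking a directing hydroxyl, is left alone.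

Step 2
Reactants: 2 (2S,3S)-2,3-epoxygeraniol
Product: 3 (2R,3S)-3-methyl-3-(4-methylpent-3-en-1-yl)oxirane-2-carbaldehyde
Conditions: nPr4NRuO4 (5 mol %), N-methylmorpholine N-oxide, 4 Å MS, CH2Cl2, rt
Reagents that add atoms: none
Why: Ley–Griffith oxidation is neutral and stops at the aldehyde, so the acid-sensitive trisubstituted epoxide and both its stereocentres survive (the descriptor at C2 changes only by priority).

Step 3
Reactants: 3 (2R,3S)-3-methyl-3-(4-methylpent-3-en-1-yl)oxirane-2-carbaldehyde
Product: 4 1-[(2S,3S)-3-methyl-3-(4-methylpent-3-en-1-yl)oxiran-2-yl]ethan-1-ol (both carbinol epimers)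
Conditions: MeMgBr, THF, −78 °C
Reagents that add atoms: methylmagnesium bromide C[Mg]Br
Why: Grignard 1,2-addition to the aldehyde is far faster than epoxide opening at low temperature, and the new carbinol centre needs no control because step 4 removes it.

Step 4
Reactants: 4 1-[(2S,3S)-3-methyl-3-(4-methylpent-3-en-1-yl)oxiran-2-yl]ethan-1-ol (both carbinol epimers)
Product: 5 1-[(2R,3S)-3-methyl-3-(4-methylpent-3-en-1-yl)oxiran-2-yl]ethan-1-one
Conditions: nPr4NRuO4 (5 mol %), N-methylmorpholine N-oxide, 4 Å MS, CH2Cl2, rt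
Reagents that add atoms: none
Why: Ley–Griffith oxidation converges both epimers on one epoxy methyl ketone without touching the epoxide or the alkene.

Step 5
Reactants: 6 prop-2-yn-1-ol
Product: 8 (Z)-3-iodo-2-methylprop-2-en-1-ol, via alkenylmagnesium alkoxide 7 (not isolated)
Conditions: MeMgBr (2.5 equiv), CuI (10 mol %), THF, 0 °C to rt; then I2, −10 °C
Reagents that add atoms: methylmagnesium bromide C[Mg]Br; iodine II
Why: Copper-catalysed, alkoxide-directed anti carbomagnesiation places methyl on C2 and magnesium on C3 cis to the CH2O group, and iodinolysis with retention fixes the Z geometry needed for an endocyclic alkene.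

Step 6
Reactants: 8 (Z)-3-iodo-2-methylprop-2-en-1-ol
Product: 9 (Z)-3-bromo-1-iodo-2-methylprop-1-ene
Conditions: CBr4, PPh3, CH2Cl2, 0 °C
Reagents that add atoms: carbon tetrabromide BrC(Br)(Br)Br
Why: Appel bromination replaces the primary allylic hydroxyl under neutral conditions without changing the alkene geometry or the vinyl iodide.

Step 7
Reactants: 5 1-[(2R,3S)-3-methyl-3-(4-methylpent-3-en-1-yl)oxiran-2-yl]ethan-1-one; 9 (Z)-3-bromo-1-iodo-2-methylprop-1-ene
Product: 11 (4Z)-5-iodo-4-methyl-1-[(2R,3S)-3-methyl-3-(4-methylpent-3-en-1-yl)oxiran-2-yl]pent-4-en-1-one, via lithium enolate 10 (not isolated)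
Conditions: LiN(iPr)2 (LDA), THF, −78 °C; then 9, DMPU, −78 to −40 °C
Reagents that add atoms: none
Why: Kinetic deprotonation occurs at the methyl group (the oxirane C–H is much less acidic), and SN2 alkylation of the enolate by the reactive primary allylic bromide joins the two fragments with all stereochemistry retained.

Step 8
Reactants: 11 (4Z)-5-iodo-4-methyl-1-[(2R,3S)-3-methyl-3-(4-methylpent-3-en-1-yl)oxiran-2-yl]pent-4-en-1-one
Product: 12 (2R,6Z)-7-iodo-2,6-dimethyl-2-(4-methylpent-3-en-1-yl)-3-oxohept-6-enal
Conditions: BF3·OEt2 (0.3 equiv), CH2Cl2, −78 to −40 °C, short contact time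
Reagents that add atoms: none
Why: In this Lewis-acid-induced 1,2-acyl shift of an α,β-epoxy ketone the epoxide opens at its tertiary carbon and the acyl group migrates to the face opposite the departing oxygen, so inversion turns the (3S) epoxide carbon into the (R) quaternary centre (later C8a) while the former C2 becomes the aldehyde.

Step 9
Reactants: 12 (2R,6Z)-7-iodo-2,6-dimethyl-2-(4-methylpent-3-en-1-yl)-3-oxohept-6-enal
Product: 13 (2R)-3-hydroxy-2,5-dimethyl-2-(4-methylpent-3-en-1-yl)cyclohept-4-en-1-one (both C3 epimers)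
Conditions: CrCl2 (6 equiv), NiCl2 (2 mol %), DMSO/THF, rt, high dilution
Reagents that add atoms: none
Why: In the Nozaki–Hiyama–Kishi reaction nickel inserts into the vinyl C–I bond with retention of the Z geometry, and the alkenyl group passes to trivalent chromium and adds only to the aldehyde (the ketone is inert), with the Z alkene holding both ends within reach for the seven-membered ring; the uncontrolled carbinol centre is erased in step 10.

Step 10
Reactants: 13 (2R)-3-hydroxy-2,5-dimethyl-2-(4-methylpent-3-en-1-yl)cyclohept-4-en-1-one (both C3 epimers)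
Product: 14 (2S)-2,5-dimethyl-2-(4-methylpent-3-en-1-yl)cyclohept-4-ene-1,3-dione
Conditions: Dess–Martin periodinane, CH2Cl2, 0 °C to rt
Reagents that add atoms: none
Why: Dess–Martin oxidation under non-nucleophilic conditions converges both epimers on one enedione without retro-aldol or retro-Claisen cleavage at the non-enolisable quaternary centre (the descriptor changes only by priority).

Step 11
Reactants: 14 (2S)-2,5-dimethyl-2-(4-methylpent-3-en-1-yl)cyclohept-4-ene-1,3-dione
Product: 15 (3R,3aS,8aS)-3a-hydroxy-6,8a-dimethyl-3-(prop-1-en-2-yl)-2,3,3a,4,5,8a-hexahydroazulen-8(1H)-one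
Conditions: MeAlCl2 (1.1 equiv), CH2Cl2, −78 to −20 °C; aqueous work-up
Reagents that add atoms: none
Why: MeAlCl2 activates the carbonyl groups of 14, the trisubstituted side-chain alkene attacks the saturated ketone carbon (C3a) through its inner carbon (C3) while an allylic methyl hydrogen passes to the carbonyl oxygen through a six-membered array, and loss of methane from the aluminium–alcohol complex makes the closure irreversible; the closest known reaction type is the alkylaluminium-halide-promoted intramolecular carbonyl-ene (Prins-type) cyclisation of δ,ε-unsaturated ketones to 2-isopropenylcyclopentanols. Ring A closes in a 5-exo-trig mode with respect to both the C=O and the C=C bond. C3a is controlled by C8a, because the three-atom tether can reach the neighbouring carbonyl only from the face on which it stands, so the fusion is cis and the hydroxyl ends up syn to the C8a methyl. C3 is controlled by the hydrogen transfer, because only the arrangement with oxygen and the CMe2 terminus on the same side of the nascent ring lets the proton reach oxygen and a trans zwitterion can only revert, so hydroxyl and isopropenyl are cis. The step needs chemoselection between the two carbonyl groups that flank C8a: the enone carbonyl C8 is deactivated by conjugation and a complexed enone accepts alkenes at its β-carbon C6, which the tether could reach only through a strained bridged ring, whereas addition at C3a keeps the enone intact. The alkylaluminium reagent also scavenges protons, which protects the new 1,1-disubstituted alkene and the tertiary alcohol.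

Step 12
Reactants: 15 (3R,3aS,8aS)-3a-hydroxy-6,8a-dimethyl-3-(prop-1-en-2-yl)-2,3,3a,4,5,8a-hexahydroazulen-8(1H)-one
Product: 16 (3R,3aS,8aS)-3a-hydroxy-6,8a-dimethyl-3-(propan-2-yl)-2,3,3a,4,5,8a-hexahydroazulen-8(1H)-one
Conditions: H2 (1 atm), RhCl(PPh3)3 (5 mol %), benzene, rt
Reagents that add atoms: none
Why: Homogeneous hydrogenation with RhCl(PPh3)3 discriminates by steric access, so the 1,1-disubstituted isopropenyl group is saturated while the trisubstituted conjugated C6–C7 alkene stays (the carvone-to-carvotanacetone type of selectivity), and no stereocentre is formed.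

Step 13
Reactants: 16 (3R,3aS,8aS)-3a-hydroxy-6,8a-dimethyl-3-(propan-2-yl)-2,3,3a,4,5,8a-hexahydroazulen-8(1H)-one
Product: 17 (3R,3aS,8R,8aR)-6,8a-dimethyl-3-(propan-2-yl)-2,3,4,5,8,8a-hexahydro-1H-azulene-3a,8-diol
Conditions: Me4NBH(OAc)3, MeCN/AcOH, −20 °C
Reagents that add atoms: none
Why: In the Evans–Saksena reduction the C3a hydroxyl replaces an acetate on boron and the bound hydride reaches the C8 carbonyl in a 1,2-sense from the hydroxyl-bearing face, which sets the (8R)-carbinol anti to the C3a hydroxyl, while the free reagent is too weak to reduce the enone on its own.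

Step 14
Reactants: 17 (3R,3aS,8R,8aR)-6,8a-dimethyl-3-(propan-2-yl)-2,3,4,5,8,8a-hexahydro-1H-azulene-3a,8-diol; 18 4-methoxybenzoyl chloride
Product: 19 (3R,3aS,8R,8aR)-3a-hydroxy-6,8a-dimethyl-3-(propan-2-yl)-1,2,3,3a,4,5,8,8a-octahydroazulen-8-yl 4-methoxybenzoate
Conditions: Et3N, DMAP (cat.), CH2Cl2, rt
Reagents that add atoms: none
Why: DMAP-catalysed acylation occurs only at the secondary allylic hydroxyl because the tertiary ring-fusion hydroxyl is too hindered, and it proceeds with retention at C8.

Compound list
1 | geraniol, (2E)-3,7-dimethylocta-2,6-dien-1-ol | CC(C)=CCC/C(C)=C/CO | starting material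
2 | (2S,3S)-2,3-epoxygeraniol, [(2S,3S)-3-methyl-3-(4-methylpent-3-en-1-yl)oxiran-2-yl]methanol | OC[C@@H]1O[C@@]1(C)CCC=C(C)C | intermediate
3 | (2R,3S)-3-methyl-3-(4-methylpent-3-en-1-yl)oxirane-2-carbaldehyde | O=C[C@@H]1O[C@@]1(C)CCC=C(C)C | intermediate
4 | 1-[(2S,3S)-3-methyl-3-(4-methylpent-3-en-1-yl)oxiran-2-yl]ethan-1-ol (both carbinol epimers) | CC(O)[C@@H]1O[C@@]1(C)CCC=C(C)C | intermediate
5 | 1-[(2R,3S)-3-methyl-3-(4-methylpent-3-en-1-yl)oxiran-2-yl]ethan-1-one | CC(=O)[C@@H]1O[C@@]1(C)CCC=C(C)C | intermediate
6 | prop-2-yn-1-ol | C#CCO | starting material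
7 | bromomagnesium (Z)-3-(bromomagnesio)-2-methylprop-2-en-1-olate (not isolated) | Br[Mg]/C=C(C)\CO[Mg]Br | intermediate
8 | (Z)-3-iodo-2-methylprop-2-en-1-ol | I/C=C(C)\CO | intermediate
9 | (Z)-3-bromo-1-iodo-2-methylprop-1-ene | I/C=C(C)\CBr | intermediate
10 | lithium enolate of 5, deprotonated at the methyl group (not isolated) | [Li]OC(=C)[C@@H]1O[C@@]1(C)CCC=C(C)C | intermediate
11 | (4Z)-5-iodo-4-methyl-1-[(2R,3S)-3-methyl-3-(4-methylpent-3-en-1-yl)oxiran-2-yl]pent-4-en-1-one | I/C=C(C)\CCC(=O)[C@@H]1O[C@@]1(C)CCC=C(C)C | intermediate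
12 | (2R,6Z)-7-iodo-2,6-dimethyl-2-(4-methylpent-3-en-1-yl)-3-oxohept-6-enal | O=C[C@@](C)(CCC=C(C)C)C(=O)CC/C(C)=C\I | intermediate
13 | (2R)-3-hydroxy-2,5-dimethyl-2-(4-methylpent-3-en-1-yl)cyclohept-4-en-1-one (both C3 epimers) | OC1C=C(C)CCC(=O)[C@]1(C)CCC=C(C)C | intermediate
14 | (2S)-2,5-dimethyl-2-(4-methylpent-3-en-1-yl)cyclohept-4-ene-1,3-dione | O=C1C=C(C)CCC(=O)[C@]1(C)CCC=C(C)C | intermediate
15 | (3R,3aS,8aS)-3a-hydroxy-6,8a-dimethyl-3-(prop-1-en-2-yl)-2,3,3a,4,5,8a-hexahydroazulen-8(1H)-one | O=C1C=C(C)CC[C@]2(O)[C@@H](C(C)=C)CC[C@]12C | intermediate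
16 | (3R,3aS,8aS)-3a-hydroxy-6,8a-dimethyl-3-(propan-2-yl)-2,3,3a,4,5,8a-hexahydroazulen-8(1H)-one | O=C1C=C(C)CC[C@]2(O)[C@@H](C(C)C)CC[C@]12C | intermediate
17 | (3R,3aS,8R,8aR)-6,8a-dimethyl-3-(propan-2-yl)-2,3,4,5,8,8a-hexahydro-1H-azulene-3a,8-diol | O[C@@H]1C=C(C)CC[C@]2(O)[C@@H](C(C)C)CC[C@]12C | intermediate
18 | 4-methoxybenzoyl chloride | COc1ccc(C(=O)Cl)cc1 | starting material
19 | (3R,3aS,8R,8aR)-3a-hydroxy-6,8a-dimethyl-3-(propan-2-yl)-1,2,3,3a,4,5,8,8a-octahydroazulen-8-yl 4-methoxybenzoate | COc1ccc(C(=O)O[C@@H]2C=C(C)CC[C@]3(O)[C@@H](C(C)C)CC[C@]23C)cc1 | target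

Total step count: 14. Longest linear sequence: 12 (steps 1–4 and 7–14); steps 5 and 6 form the short branch.

Steps most likely to fail

Step 11. The unactivated ketone may be too poor an enophile. Methyl transfer from aluminium, chloride capture or hydride and alkyl shifts of the zwitterion, or attack at the enone carbonyl could then set in before closure. The fallback reverses the polarity, so that a nucleophilic allylmetal attacks a carbonyl group that is not activated. It sets out from 14. Allylic oxidation of the (E)-methyl group of the side chain (SeO2 cat., t-BuOOH, CH2Cl2) should give (2S)-2-[(3E)-5-hydroxy-4-methylpent-3-en-1-yl]-2,5-dimethylcyclohept-4-ene-1,3-dione F1. Appel bromination should give (2S)-2-[(3E)-5-bromo-4-methylpent-3-en-1-yl]-2,5-dimethylcyclohept-4-ene-1,3-dione F2. A zinc Barbier closure (Zn, THF/aq NH4Cl) should then form the same C3–C3a bond through the γ-carbon of the allylzinc. Its closed six-membered transition state again places oxygen and isopropenyl cis. The fallback comes back to the route at 15.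

Step 8. A hydride shift to the 1,2-diketone could compete with the acyl shift. The freed aldehyde could also close onto the side-chain alkene under the small Lewis acid. In the fallback the migrating carbon is taken to the alcohol level, so that no free 1,3-dicarbonyl compound meets a small Lewis acid. It sets out from 11.
- NaBH4/CeCl3·7H2O should give (4Z)-5-iodo-4-methyl-1-[(2S,3S)-3-methyl-3-(4-methylpent-3-en-1-yl)oxiran-2-yl]pent-4-en-1-ol F3.
- TBSOTf/2,6-lutidine should give its tert-butyldimethylsilyl ether F4.
- Methylaluminium bis(4-bromo-2,6-di-tert-butylphenoxide) should induce the epoxy silyl ether rearrangement (siloxyalkyl shift with the same inversion) to (2S,6Z)-3-(tert-butyldimethylsilyloxy)-7-iodo-2,6-dimethyl-2-(4-methylpent-3-en-1-yl)hept-6-enal F5.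
- CrCl2/NiCl2 closure should give 7-(tert-butyldimethylsilyloxy)-1,4-dimethyl-1-(4-methylpent-3-en-1-yl)cyclohept-3-en-2-ol F6.
- Bu4NF should give 2,5-dimethyl-2-(4-methylpent-3-en-1-yl)cyclohept-4-ene-1,3-diol F7.
- Double Dess–Martin oxidation comes back to the route at 14.

Step 13. The hindered tertiary hydroxyl may exchange slowly on boron, so that undirected hydride attack on the other face erodes the facial selectivity. In the fallback, external attack is made the only pathway and the centre is inverted during esterification. It sets out from 16. NaBH4/CeCl3·7H2O in MeOH is expected to approach anti to the C8a methyl and the C3a hydroxyl. It should give (3R,3aS,8S,8aR)-6,8a-dimethyl-3-(propan-2-yl)-2,3,4,5,8,8a-hexahydro-1H-azulene-3a,8-diol F8. Mitsunobu esterification (PPh3, DIAD, 4-methoxybenzoic acid) should invert C8 and come back to the route directly at 19.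

Further compounds
F1 | step 11 | (2S)-2-[(3E)-5-hydroxy-4-methylpent-3-en-1-yl]-2,5-dimethylcyclohept-4-ene-1,3-dione | O=C1C=C(C)CCC(=O)[C@]1(C)CC/C=C(\C)CO
F2 | step 11 | (2S)-2-[(3E)-5-bromo-4-methylpent-3-en-1-yl]-2,5-dimethylcyclohept-4-ene-1,3-dione | O=C1C=C(C)CCC(=O)[C@]1(C)CC/C=C(\C)CBr
F3 | step 8 | (4Z)-5-iodo-4-methyl-1-[(2S,3S)-3-methyl-3-(4-methylpent-3-en-1-yl)oxiran-2-yl]pent-4-en-1-ol (both carbinol epimers) | I/C=C(C)\CCC(O)[C@@H]1O[C@@]1(C)CCC=C(C)C
F4 | step 8 | tert-butyldimethylsilyl ether of F3 | I/C=C(C)\CCC(O[Si](C)(C)C(C)(C)C)[C@@H]1O[C@@]1(C)CCC=C(C)C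
F5 | step 8 | (2S,6Z)-3-(tert-butyldimethylsilyloxy)-7-iodo-2,6-dimethyl-2-(4-methylpent-3-en-1-yl)hept-6-enal (both C3 epimers) | O=C[C@@](C)(CCC=C(C)C)C(O[Si](C)(C)C(C)(C)C)CC/C(C)=C\I
F6 | step 8 | 7-(tert-butyldimethylsilyloxy)-1,4-dimethyl-1-(4-methylpent-3-en-1-yl)cyclohept-3-en-2-ol (quaternary centre as in 13, oxygenated centres as mixtures) | OC1C=C(C)CCC(O[Si](C)(C)C(C)(C)C)[C@]1(C)CCC=C(C)C
F7 | step 8 | 2,5-dimethyl-2-(4-methylpent-3-en-1-yl)cyclohept-4-ene-1,3-diol (quaternary centre as in 13, carbinol centres as mixtures) | OC1C=C(C)CCC(O)[C@]1(C)CCC=C(C)C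
F8 | step 13 | (3R,3aS,8S,8aR)-6,8a-dimethyl-3-(propan-2-yl)-2,3,4,5,8,8a-hexahydro-1H-azulene-3a,8-diol | O[C@H]1C=C(C)CC[C@]2(O)[C@@H](C(C)C)CC[C@]12C
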